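**Plan**

- Retrosynthesis: the pivalate on O4' and the prenyl group on O7 are cut first. Ring A is then cut at C4a–C5 (ring expansion) and at C8–C8a (carbonyl addition of a metalated pyranone). The C2–C1' biaryl bond is cut last (Suzuki coupling).
- Forward: ring C is bought as a 3-hydroxy-4-pyranone, brominated and O-methylated. Ring B is joined by cross-coupling, a squarate-derived four-carbon unit is attached at pyranone C6, and ring A is grown last.
- Enabling feature: on ring A the 5-OH and 8-OMe are para, with O7 between C6–H and C8. This is a hydroquinone monomethyl ether, which a 4-methoxy-3-alkoxycyclobutenone bonded to the pyranone carbon next to O1 (future C8a) delivers onto the neighbouring pyranone C–H carbon (future C4a).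
- Stereochemistry: the target has no stereocentre and no stereogenic alkene. The one carbinol stereocentre on the way is racemic and is erased in the ring expansion. The only geometry that matters, that of the dienylketene, is set by torquoselectivity.
- End game: the isopropyl group on O7 is exchanged for prenyl while the 5-OH stays chelated, then the pivalate is removed.

Key step: step 8

Assumption: pyromeconic acid, the guaiacol boronate, diisopropyl squarate and prenyl bromide are taken as purchasable, and racemic intermediates are acceptable because the target is achiral.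

**Route**

Step 1
Reactants: 1 pyromeconic acid (3-hydroxy-4H-pyran-4-one)
Product: 2 2-bromo-3-hydroxy-4H-pyran-4-one
Conditions: NBS, MeCN, 0 °C → rt
Reagents that add atoms: N-bromosuccinimide, O=C1CCC(=O)N1Br
Why: Electrophilic bromination of an enol; the 3-hydroxyl makes C2, the other carbon of the enolic C2=C3 bond, the only strongly nucleophilic ring carbon, as in the halogenation of kojic acid next to its hydroxyl.

Step 2
Reactants: 2 2-bromo-3-hydroxy-4H-pyran-4-one
Product: 3 2-bromo-3-methoxy-4H-pyran-4-one
Conditions: MeI, K2CO3, acetone, 50 °C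
Reagents that add atoms: iodomethane, CI
Why: Williamson O-methylation of the acidic enolic hydroxyl under weak base, conditions under which the vinylogous acyl bromide should remain intact.

Step 3
Reactants: 4 2-methoxy-4-(4,4,5,5-tetramethyl-1,3,2-dioxaborolan-2-yl)phenol
Product: 5 2-methoxy-4-(4,4,5,5-tetramethyl-1,3,2-dioxaborolan-2-yl)phenyl pivalate
Conditions: PivCl, Et3N, DMAP (cat.), CH2Cl2, 0 °C → rt
Reagents that add atoms: pivaloyl chloride, CC(C)(C)C(Cl)=O
Why: DMAP-catalysed acylation of the phenol; the hindered ester is chosen because it should survive coupling base, a hindered amide base, Ag2O, heat and BCl3 and still fall to methoxide at the end, and the pinacol boronate is inert to acylation.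

Step 4
Reactants: 3 2-bromo-3-methoxy-4H-pyran-4-one; 5 2-methoxy-4-(4,4,5,5-tetramethyl-1,3,2-dioxaborolan-2-yl)phenyl pivalate
Product: 6 2-methoxy-4-(3-methoxy-4-oxo-4H-pyran-2-yl)phenyl pivalate
Conditions: Pd(PPh3)4 (5 mol %), K3PO4, 1,4-dioxane–H2O (20:1), 80 °C
Reagents that add atoms: none
Why: Suzuki–Miyaura coupling; the 2-bromopyranone is a vinylogous acyl bromide that adds readily to zerovalent palladium, and phosphate in nearly anhydrous dioxane should spare both the pivalate and the pyranone ring.

Step 5
Reactants: 7 diisopropyl squarate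
Product: 9 3-isopropoxycyclobut-3-ene-1,2-dione, via hydroxycyclobutenone 8 (not isolated)
Conditions: LiAlH(OtBu)3, THF, −78 → −20 °C; then 6 M HCl, CH2Cl2, rt
Reagents that add atoms: water, O
Why: Hydride mono-reduction of one vinylogous ester carbonyl by the bulky alkoxyaluminium hydride stops at the hydroxycyclobutenone, and acid then ionises the allylic hydroxyl, water adds at the alkoxy-bearing terminus and isopropanol is lost, which is the established way from dialkyl squarates to alkyl semisquarates.

Step 6
Reactants: 6 2-methoxy-4-(3-methoxy-4-oxo-4H-pyran-2-yl)phenyl pivalate; 9 3-isopropoxycyclobut-3-ene-1,2-dione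
Product: 11 racemic 4-[6-(1-hydroxy-2-isopropoxy-4-oxocyclobut-2-en-1-yl)-3-methoxy-4-oxo-4H-pyran-2-yl]-2-methoxyphenyl pivalate, via C6-magnesiated pyranone 10 (not isolated)
Conditions: TMPMgCl·LiCl (1.2 equiv), THF, −40 °C; cannulated into 9 (1.3 equiv), THF, −78 °C; aq. NH4Cl
Reagents that add atoms: none
Why: Magnesiation with the Knochel–Hauser base (TMP = 2,2,6,6-tetramethylpiperidide) should remove the most acidic ring proton, C6–H next to the ring oxygen and β to the carbonyl (the position metalated by TMP bases in chromones), and the organomagnesium then adds 1,2 to the more electrophilic carbonyl of the dione, the one beside the isopropoxy carbon that is not part of the vinylogous ester, following the known regiochemistry of organometallic addition to 3-alkoxycyclobutenediones; the new quaternary carbinol carbon forms racemic.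

Step 7
Reactants: 11 racemic 4-[6-(1-hydroxy-2-isopropoxy-4-oxocyclobut-2-en-1-yl)-3-methoxy-4-oxo-4H-pyran-2-yl]-2-methoxyphenyl pivalate
Product: 12 racemic 4-[6-(1-methoxy-2-isopropoxy-4-oxocyclobut-2-en-1-yl)-3-methoxy-4-oxo-4H-pyran-2-yl]-2-methoxyphenyl pivalate
Conditions: MeI, Ag2O, 4 Å MS, MeCN, rt, dark
Reagents that add atoms: iodomethane, CI
Why: Purdie methylation (Ag2O/MeI) is the standard way of capping tertiary 4-hydroxycyclobutenones without base-induced ring cleavage, and these neutral conditions should not alkylate the pyranone carbonyl oxygen as methyl triflate could.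

Step 8
Reactants: 12 racemic 4-[6-(1-methoxy-2-isopropoxy-4-oxocyclobut-2-en-1-yl)-3-methoxy-4-oxo-4H-pyran-2-yl]-2-methoxyphenyl pivalate
Product: 15 5-hydroxy-7-isopropoxy-3,8-dimethoxy-2-[3-methoxy-4-(pivaloyloxy)phenyl]-4H-chromen-4-one, via dienylketene 13 (not isolated), via 4a-H cyclohexadienone 14 (not isolated)
Conditions: toluene (0.01 M, degassed), 110 °C, under argon
Reagents that add atoms: none
Why: Heating should open the cyclobutenone by conrotatory four-electron electrocyclic ring opening to the dienylketene 13, whose ketene carbon then bonds to pyranone C5 (the nucleophilic α-carbon of the vinylogous ester) in a disrotatory six-electron electrocyclization, after which the 4a-H cyclohexadienone 14 enolises to the aromatic, chelated 5-hydroxychromone. The closest known reaction type is the Moore rearrangement of 4-aryl-, 4-heteroaryl- and 4-alkenyl-4-alkoxycyclobutenones to hydroquinone monoethers, in which the 4-oxopyranyl group here plays the alkenyl partner and is the least documented member of that class. The one ring closed, carbocyclic ring A, forms by six-electron electrocyclic closure at the C4a–C5 bond followed by tautomerisation. No stereocentre is created, since the racemic quaternary carbon of 12 becomes the sp2 carbon C8 and the transient C4a–H centre of 14 is lost on aromatisation. The selectivity needed is torquoselectivity in the ring opening, secured by the 4-methoxy donor, which rotates outward and so places the pyranone cis to the ketene; regiochemistry needs no control because the constitution of 12 maps the ketene carbon, the CH, the isopropoxy carbon and the methoxy carbon onto C5, C6, C7 and C8, and C5 is the only pyranone carbon that can close. High dilution and exclusion of water and oxygen should keep the ketene from intermolecular capture.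

Step 9
Reactants: 15 5-hydroxy-7-isopropoxy-3,8-dimethoxy-2-[3-methoxy-4-(pivaloyloxy)phenyl]-4H-chromen-4-one
Product: 16 5,7-dihydroxy-3,8-dimethoxy-2-[3-methoxy-4-(pivaloyloxy)phenyl]-4H-chromen-4-one
Conditions: BCl3 (3 equiv), CH2Cl2, −78 → 0 °C; then H2O
Reagents that add atoms: none
Why: Lewis acid ether cleavage; BCl3 removes secondary alkyl aryl ethers by an ionising pathway much faster than methyl ethers, so the isopropyl group should be lost while the three methyl ethers and the pivalate remain, the 5-hydroxyl being tied up first as a boron chelate with the C4 carbonyl, which also shields the 3-methoxy group.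

Step 10
Reactants: 16 5,7-dihydroxy-3,8-dimethoxy-2-[3-methoxy-4-(pivaloyloxy)phenyl]-4H-chromen-4-one; 17 prenyl bromide (1-bromo-3-methylbut-2-ene)
Product: 18 5-hydroxy-3,8-dimethoxy-7-(3-methylbut-2-enyloxy)-2-[3-methoxy-4-(pivaloyloxy)phenyl]-4H-chromen-4-one
Conditions: 17 (1.1 equiv), K2CO3 (1.1 equiv), acetone, 40 °C
Reagents that add atoms: none
Why: Williamson alkylation under weak base; the 7-hydroxyl, para to the carbonyl, is the most acidic and the only phenol not hydrogen-bonded, whereas the 5-hydroxyl is held in the chelate with the C4 carbonyl and should not react with one equivalent of carbonate and bromide.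

Step 11
Reactants: 18 5-hydroxy-3,8-dimethoxy-7-(3-methylbut-2-enyloxy)-2-[3-methoxy-4-(pivaloyloxy)phenyl]-4H-chromen-4-one
Product: 19 5,4'-dihydroxy-3,8,3'-trimethoxy-7-prenyloxyflavone
Conditions: NaOMe (2.2 equiv), MeOH–THF, 0 °C → rt; then AcOH
Reagents that add atoms: none
Why: Methoxide transesterification of the aryl pivalate releases the phenol, and the prenyl ether, the methyl ethers and the chromone should be stable to methoxide at room temperature.

**Compound list**

1 | pyromeconic acid (3-hydroxy-4H-pyran-4-one) | O=c1ccocc1O | starting material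
2 | 2-bromo-3-hydroxy-4H-pyran-4-one | O=c1ccoc(Br)c1O | intermediate
3 | 2-bromo-3-methoxy-4H-pyran-4-one | COc1c(Br)occc1=O | intermediate
4 | 2-methoxy-4-(4,4,5,5-tetramethyl-1,3,2-dioxaborolan-2-yl)phenol | COc1cc(B2OC(C)(C)C(C)(C)O2)ccc1O | starting material
5 | 2-methoxy-4-(4,4,5,5-tetramethyl-1,3,2-dioxaborolan-2-yl)phenyl pivalate | COc1cc(B2OC(C)(C)C(C)(C)O2)ccc1OC(=O)C(C)(C)C | intermediate
6 | 2-methoxy-4-(3-methoxy-4-oxo-4H-pyran-2-yl)phenyl pivalate | COc1cc(-c2occc(=O)c2OC)ccc1OC(=O)C(C)(C)C | intermediate
7 | diisopropyl squarate | CC(C)OC1=C(OC(C)C)C(=O)C1=O | starting material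
8 | racemic 4-hydroxy-2,3-diisopropoxycyclobut-2-en-1-one (formed in the flask) | CC(C)OC1=C(OC(C)C)C(O)C1=O | intermediate
9 | 3-isopropoxycyclobut-3-ene-1,2-dione (isopropyl semisquarate) | CC(C)OC1=CC(=O)C1=O | intermediate
10 | C6-magnesiated pyranone, chloromagnesium species as its LiCl complex (formed in the flask) | COc1cc(-c2oc([Mg]Cl)cc(=O)c2OC)ccc1OC(=O)C(C)(C)C.[Li+].[Cl-] | intermediate
11 | racemic 4-[6-(1-hydroxy-2-isopropoxy-4-oxocyclobut-2-en-1-yl)-3-methoxy-4-oxo-4H-pyran-2-yl]-2-methoxyphenyl pivalate | O=C1C=C(OC(C)C)C1(O)c1cc(=O)c(OC)c(-c2ccc(OC(=O)C(C)(C)C)c(OC)c2)o1 | intermediate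
12 | racemic 4-[6-(1-methoxy-2-isopropoxy-4-oxocyclobut-2-en-1-yl)-3-methoxy-4-oxo-4H-pyran-2-yl]-2-methoxyphenyl pivalate | O=C1C=C(OC(C)C)C1(OC)c1cc(=O)c(OC)c(-c2ccc(OC(=O)C(C)(C)C)c(OC)c2)o1 | intermediate
13 | (Z)-dienylketene, pyranone cis to the ketene chain (formed in the flask) | O=C=C/C(OC(C)C)=C(/OC)c1cc(=O)c(OC)c(-c2ccc(OC(=O)C(C)(C)C)c(OC)c2)o1 | intermediate
14 | racemic 4a-H cyclohexadienone, keto tautomer of 15 (formed in the flask) | O=C1C=C(OC(C)C)C(OC)=C2OC(c3ccc(OC(=O)C(C)(C)C)c(OC)c3)=C(OC)C(=O)C12 | intermediate
15 | 5-hydroxy-7-isopropoxy-3,8-dimethoxy-2-[3-methoxy-4-(pivaloyloxy)phenyl]-4H-chromen-4-one | COc1cc(-c2oc3c(OC)c(OC(C)C)cc(O)c3c(=O)c2OC)ccc1OC(=O)C(C)(C)C | intermediate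
16 | 5,7-dihydroxy-3,8-dimethoxy-2-[3-methoxy-4-(pivaloyloxy)phenyl]-4H-chromen-4-one | COc1cc(-c2oc3c(OC)c(O)cc(O)c3c(=O)c2OC)ccc1OC(=O)C(C)(C)C | intermediate
17 | prenyl bromide (1-bromo-3-methylbut-2-ene) | CC(C)=CCBr | starting material
18 | 5-hydroxy-3,8-dimethoxy-7-(3-methylbut-2-enyloxy)-2-[3-methoxy-4-(pivaloyloxy)phenyl]-4H-chromen-4-one | COc1cc(-c2oc3c(OC)c(OCC=C(C)C)cc(O)c3c(=O)c2OC)ccc1OC(=O)C(C)(C)C | intermediate
19 | 5,4'-dihydroxy-3,8,3'-trimethoxy-7-prenyloxyflavone | COc1cc(-c2oc3c(OC)c(OCC=C(C)C)cc(O)c3c(=O)c2OC)ccc1O | target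

**Count**

Total steps: 11. Longest linear sequence: 9 steps (steps 1, 2, 4, 6, 7, 8, 9, 10, 11, from pyromeconic acid).

**Steps most likely to fail**

Step 6. The deprotonation may be unselective (pyranone C5 or the position next to the pivalate instead of C6), the amide base may attack the ester, or the magnesiated pyranone may add to a second pyranone before it meets the dione. The fallback sets out from 6 and separates metalation from carbonyl addition. Compound 6 would be zincated with the milder, ester-tolerant amide TMP2Zn·2MgCl2·2LiCl (THF, −30 °C), and the zinc species quenched with iodine to give 4-(6-iodo-3-methoxy-4-oxo-4H-pyran-2-yl)-2-methoxyphenyl pivalate F1, whose constitution can be checked before material is committed. Iodine–magnesium exchange with iPrMgCl·LiCl in THF at −78 °C would then generate the organomagnesium at a temperature where it is stable, so this fallback comes back to the route at 10, which is added to 9 as in step 6.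

Step 8. The six-electron closure onto the pyranone may be slow, so that the dienylketene is consumed by oligomerisation or by traces of nucleophiles, the more so as the tertiary methyl ether must lie beside the ring oxygen in the closing conformer. The fallback sets out from 11 and runs the ring expansion in its most documented form, on the free carbinol. Heating 11 in degassed toluene or p-xylene under argon should give the hydroquinone 4-(5,8-dihydroxy-7-isopropoxy-3-methoxy-4-oxo-4H-chromen-2-yl)-2-methoxyphenyl pivalate F2. The methyl group is then introduced after ring formation: one equivalent of Me2SO4 with K2CO3 in acetone under argon should alkylate only the 8-hydroxyl, because the 5-hydroxyl is chelated to the C4 carbonyl. This comes back to the route at 15.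

Step 9. The Lewis acid may also remove the 8-methyl ether (which can bind boron together with O7) or the 3-methyl ether next to the carbonyl, or the cleavage may stall on the boron chelate. The fallback sets out from 9 and avoids any dealkylation by bringing the prenyl ether in with the four-carbon unit. Base-catalysed alkoxy exchange of 9 with excess 3-methylbut-2-en-1-ol (cat. Et3N, CH2Cl2, rt, isopropanol removed under reduced pressure) should give 3-(3-methylbut-2-enyloxy)cyclobut-3-ene-1,2-dione F3. Addition of 10 as in step 6 would give racemic 4-{6-[1-hydroxy-2-(3-methylbut-2-enyloxy)-4-oxocyclobut-2-en-1-yl]-3-methoxy-4-oxo-4H-pyran-2-yl}-2-methoxyphenyl pivalate F4. Methylation with MeI and Ag2O as in step 7 would give racemic 4-{6-[1-methoxy-2-(3-methylbut-2-enyloxy)-4-oxocyclobut-2-en-1-yl]-3-methoxy-4-oxo-4H-pyran-2-yl}-2-methoxyphenyl pivalate F5. Heating F5 in toluene at 110 °C, below the temperature at which allyl vinyl ether or aryl prenyl ether Claisen shifts become fast, should give the prenyl ether directly, so this fallback comes back to the route at 18 and by-passes steps 9 and 10.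

**Further compounds**

F1 | step 6 | 4-(6-iodo-3-methoxy-4-oxo-4H-pyran-2-yl)-2-methoxyphenyl pivalate | COc1cc(-c2oc(I)cc(=O)c2OC)ccc1OC(=O)C(C)(C)C
F2 | step 8 | 4-(5,8-dihydroxy-7-isopropoxy-3-methoxy-4-oxo-4H-chromen-2-yl)-2-methoxyphenyl pivalate | COc1cc(-c2oc3c(O)c(OC(C)C)cc(O)c3c(=O)c2OC)ccc1OC(=O)C(C)(C)C
F3 | step 9 | 3-(3-methylbut-2-enyloxy)cyclobut-3-ene-1,2-dione | CC(C)=CCOC1=CC(=O)C1=O
F4 | step 9 | racemic 4-{6-[1-hydroxy-2-(3-methylbut-2-enyloxy)-4-oxocyclobut-2-en-1-yl]-3-methoxy-4-oxo-4H-pyran-2-yl}-2-methoxyphenyl pivalate | O=C1C=C(OCC=C(C)C)C1(O)c1cc(=O)c(OC)c(-c2ccc(OC(=O)C(C)(C)C)c(OC)c2)o1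
F5 | step 9 | racemic 4-{6-[1-methoxy-2-(3-methylbut-2-enyloxy)-4-oxocyclobut-2-en-1-yl]-3-methoxy-4-oxo-4H-pyran-2-yl}-2-methoxyphenyl pivalate | O=C1C=C(OCC=C(C)C)C1(OC)c1cc(=O)c(OC)c(-c2ccc(OC(=O)C(C)(C)C)c(OC)c2)o1
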